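**Plan**

1. Numbering: five-membered ring C1(Me)–C2–C3–C4(OH, iPr)–C5(H); seven-membered ring C1–C5–C6(O-ester)–C7–C8(Me)=C9–C10. The enabling feature is that C6 and C9 are 1,4-related across C7–C8, so C6–C7–C8–C9–C10 is a cyclopentane-1,3-dione with the ring-fusion carbons C5 and C1 inserted between C6 and C10, and O4 sits 1,3 to O6.
2. Retrosynthetic cuts: the C6 ester C–O bond; the C8=C9 alkene and C6 carbinol back to a C6,C9-dione; C6–C10 re-closed (aldol sense) to a cyclobutane; the cyclobutane cut at C5–C6 and C1–C10 into a cyclopentenol and the dione enol, held together as an O4–Si–O6 silyl ketal.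
3. Forward order: cyclopentene by ring contraction of (S)-terpinen-4-ol; silicon tether; [2+2] photocycloaddition (cyclobutane plus dioxasilinane); C8 methylation; retro-aldol opening to the seven-membered ring; adjustment of C9, C5 and C6; acylation.
4. Stereochemistry: C4 comes from (S)-terpinen-4-ol; the tether delivers the enone to the O4 face and so fixes C1 (and, transiently, C5, C6 and C10).
5. C5 is then inverted by kinetic protonation of a C5 enolate; C6 is set by dissolving-metal reduction to the equatorial alcohol.
6. The tether is used because an untethered 3-oxy-enone would be expected to bond its oxygen-bearing carbon to the methyl-bearing alkene carbon C1, the wrong orientation, and to show weak facial preference.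

Key step: step 7

**Route**

Step 1
Reactants: 1 (S)-terpinen-4-ol
Product: 2 (S)-terpinen-4-ol triethylsilyl ether
Conditions: Et3SiOTf, 2,6-lutidine, CH2Cl2, −78 → 0 °C
Reagents that add atoms: triethylsilyl trifluoromethanesulfonate, CC[Si](CC)(CC)OS(=O)(=O)C(F)(F)F
Why: Silyl triflate/2,6-lutidine silylation of a hindered tertiary alcohol; the ether should block β-elimination of the C4 oxygen during the aldol condensation and the decarbonylation.

Step 2
Reactants: 2 (S)-terpinen-4-ol triethylsilyl ether
Product: 4 (S)-3-isopropyl-6-oxo-3-(triethylsilyloxy)heptanal, via ozonide 3 (not isolated)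
Conditions: O3, CH2Cl2, −78 °C; then Me2S, −78 °C → rt
Reagents that add atoms: ozone, [O-][O+]=O
Why: Ozonolysis of the trisubstituted ring alkene with reductive work-up should give the methyl ketone and the aldehyde while leaving the quaternary carbinol centre untouched.

Step 3
Reactants: 4 (S)-3-isopropyl-6-oxo-3-(triethylsilyloxy)heptanal
Product: 5 (R)-5-isopropyl-2-methyl-5-(triethylsilyloxy)cyclopent-1-ene-1-carbaldehyde
Conditions: piperidine, AcOH (cat.), benzene, 4 Å MS, rt → 50 °C
Reagents that add atoms: none
Why: Amine-catalysed intramolecular aldol condensation, in which the enamine of the aldehyde adds to the methyl ketone (5-exo closure) and dehydrates, the usual course of 6-oxoheptanals under piperidinium acetate (cyclopentene carbaldehyde rather than acetylcyclopentene).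

Step 4
Reactants: 5 (R)-5-isopropyl-2-methyl-5-(triethylsilyloxy)cyclopent-1-ene-1-carbaldehyde
Product: 6 (R)-triethyl[(1-isopropyl-3-methylcyclopent-2-en-1-yl)oxy]silane
Conditions: RhCl(PPh3)3 (1.05 equiv), PhCN, 130 °C
Reagents that add atoms: none
Why: Tsuji–Wilkinson decarbonylation (oxidative addition of the aldehyde C–H bond to rhodium, CO extrusion, reductive elimination) should replace CHO by H with the ring alkene left in place.

Step 5
Reactants: 6 (R)-triethyl[(1-isopropyl-3-methylcyclopent-2-en-1-yl)oxy]silane
Product: 7 (R)-1-isopropyl-3-methylcyclopent-2-en-1-ol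
Conditions: Bu4NF, THF, rt → 40 °C
Reagents that add atoms: none
Why: Fluoride desilylation under basic, non-ionising conditions, which should spare the acid-sensitive tertiary allylic alcohol.

Step 6
Reactants: 7 (R)-1-isopropyl-3-methylcyclopent-2-en-1-ol; 8 cyclopentane-1,3-dione
Product: 10 3-{[diisopropyl((R)-1-isopropyl-3-methylcyclopent-2-en-1-yloxy)silyl]oxy}cyclopent-2-en-1-one, via silyl triflate 9 (not isolated)
Conditions: iPr2Si(OTf)2, 2,6-lutidine, CH2Cl2, −78 → 0 °C; then 8, Et3N, 0 °C → rt; filtration, no aqueous work-up
Reagents that add atoms: diisopropylsilyl bis(trifluoromethanesulfonate), CC(C)[Si](OS(=O)(=O)C(F)(F)F)(OS(=O)(=O)C(F)(F)F)C(C)C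
Why: Stepwise nucleophilic substitution at silicon (unsymmetrical silyl ketal formation): the hindered alcohol should displace only one triflate, and the acidic enol of the 1,3-dione is then O-silylated to the moisture-sensitive vinylogous silyl ester, which is used crude.

Step 7
Reactants: 10 silyl-ketal-tethered enone
Product: 11 cis-anti-cis photoadduct (cyclobutane C1–C5–C6–C10, ketone at C9, 2,2-diisopropyl-1,3-dioxa-2-silinane across O4 and O6)
Conditions: hν (medium-pressure Hg lamp, Pyrex, λ > 290 nm), degassed cyclohexane, 5 mM, 10 °C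
Reagents that add atoms: none
Why: Excitation of the 3-silyloxy enone and intersystem crossing give the triplet, whose β-carbon C6 bonds first to C5 (6-exo-trig closure of the 1,3-dioxa-2-silinane ring), leaving a tertiary radical at C1 and an α-keto radical at C10 that combine after spin inversion (C1–C10) to close the cyclobutane. The closest known reaction is the intramolecular enone–alkene [2+2] photocycloaddition of 3-oxy-enones that carry the alkene on the enol oxygen through a temporary tether, the photochemical half of a de Mayo reaction. C5 and C6 are controlled by the tether, because the six-membered silyl ketal can only be cis-fused to the cyclopentene and so delivers C6 to the face of O4 fixed in compound 1; C1 follows because the biradical can only close a cis-fused bicyclo[3.2.0] unit, and C10 from the cis fusion of cyclobutane and cyclopentanone, which gives the cis-anti-cis adduct. The step needs C6 to join the CH carbon C5 (and C10 the methyl-bearing C1) and addition anti to the isopropyl group; the four-atom C4–O–Si–O link should secure both, since the crossed mode would need a seven-membered ring and approach from the isopropyl face is geometrically excluded. Pyrex-filtered light limits secondary photolysis of the ketone product, and a dry hydrocarbon solvent protects the silyl enol ether.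

Step 8
Reactants: 11 cis-anti-cis photoadduct
Product: 13 C8-methylated photoadduct (methyl on the convex face), via lithium enolate 12 (not isolated)
Conditions: LiN(iPr)2 (LDA), THF, −78 °C; then MeI, −78 → −30 °C
Reagents that add atoms: iodomethane, CI
Why: Kinetic enolate alkylation, regiospecific because the ketone can enolise only towards C8 (C10 is a cyclobutane ring-fusion carbon); the C8 centre is removed in step 11.

Step 9
Reactants: 13 C8-methylated photoadduct
Product: 15 cis-fused 4-hydroxydaucane-6,9-dione (C8 epimers), via cyclobutanediol 14 (not isolated)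
Conditions: Bu4NF, AcOH, THF, 0 °C → rt
Reagents that add atoms: none
Why: Fluoride removes the silylene and the liberated β-keto cyclobutanol should open by strain-driven retro-aldol cleavage of C6–C10 (second half of the de Mayo reaction), merging the four- and five-membered rings into the cycloheptane-1,4-dione, with acetic acid buffering against retro-aldol of the new tertiary β-hydroxy ketone.

Step 10
Reactants: 15 cis-fused 4-hydroxydaucane-6,9-dione
Product: 16 4-O-triethylsilyl ether of 15
Conditions: Et3SiOTf, 2,6-lutidine, CH2Cl2, −78 → −40 °C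
Reagents that add atoms: triethylsilyl trifluoromethanesulfonate, CC[Si](CC)(CC)OS(=O)(=O)C(F)(F)F
Why: Silyl triflate/2,6-lutidine protection of a β-hydroxy ketone at low temperature; the free tertiary alcohol would otherwise add to the enedione and dienone of the next steps (oxa-Michael) or fragment by retro-aldol under base.

Step 11
Reactants: 16 silylated cis-fused 6,9-dione
Product: 17 cis-fused 4-(triethylsilyloxy)dauc-7-ene-6,9-dione
Conditions: 2-iodoxybenzoic acid (IBX), DMSO, 70 °C
Reagents that add atoms: none
Why: IBX dehydrogenation of a ketone to an enone, here a 1,4-diketone to the ene-1,4-dione; C7–C8 is the only bond that can be desaturated because C4 and C1 are quaternary, so enolisation of either ketone leads to the same product.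

Step 12
Reactants: 17 cis-fused dauc-7-ene-6,9-dione
Product: 19 C9 dienyl triflate (C7=C8, C9=C10, ketone at C6), via potassium enolate 18 (not isolated)
Conditions: KN(SiMe3)2 (KHMDS), THF, −78 °C; then PhNTf2, −78 → −40 °C
Reagents that add atoms: N-phenylbis(trifluoromethanesulfonimide), O=S(=O)(N(c1ccccc1)S(=O)(=O)C(F)(F)F)C(F)(F)F
Why: Enolate O-triflation; with C7 and C8 sp2 the only α-hydrogens are at C10 and at the buried C5 methine, so the hindered base should deprotonate C10 and the trapped C9 enolate distinguishes C9 from C6.

Step 13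
Reactants: 19 C9 dienyl triflate
Product: 20 cis-fused 4-(triethylsilyloxy)dauca-7,9-dien-6-one
Conditions: Pd(OAc)2 (5 mol %), PPh3, HCO2H, Et3N, DMF, 60 °C
Reagents that add atoms: none
Why: Palladium-catalysed formate reduction of an enol triflate (oxidative addition to zerovalent palladium, formate exchange, decarboxylation, reductive elimination), which tolerates conjugated ketones.

Step 14
Reactants: 20 cis-fused dauca-7,9-dien-6-one
Product: 22 trans-fused 4-(triethylsilyloxy)dauca-7,9-dien-6-one (H5 trans to the C1 methyl), via lithium trienolate 21 (not isolated)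
Conditions: LiN(iPr)2 (LDA), THF, −78 °C; then 2,6-di-tert-butyl-4-methylphenol, −78 °C
Reagents that add atoms: none
Why: Kinetic α′-deprotonation of the dienone (C5–H is its only α-hydrogen) and irreversible kinetic protonation of the tub-shaped cycloheptatrienolate on its convex face, anti to the angular methyl and the isopropyl group, should give the less stable trans ring fusion, with the bulky phenol and low temperature preventing equilibration.

Step 15
Reactants: 22 trans-fused dauca-7,9-dien-6-one
Product: 25 4-O-triethylsilyl dauc-8-ene-4,6-diol with the target configuration (O6 cis to H5), via lithium dienolate 23 (not isolated), via β,γ-enone 24 (not isolated)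
Conditions: Li, NH3(l)/THF, t-BuOH (1 equiv), −78 °C; then MeOH, −78 → −33 °C; NH4Cl
Reagents that add atoms: none
Why: Dissolving-metal reduction of a linear dienone: 1,6-addition (proton at C10) gives the dienolate, kinetic α-protonation at C7 by methanol places the alkene at C8=C9, and the unconjugated ketone is reduced at once by the excess metal to the thermodynamically preferred equatorial alcohol, which avoids the 1,3-diaxial clash with the angular methyl.

Step 16
Reactants: 25 4-O-triethylsilyl dauc-8-ene-4,6-diol; 26 3,4-dimethoxybenzoyl chloride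
Product: 27 4-O-triethylsilyl ether of the target ester
Conditions: DMAP, Et3N, CH2Cl2, rt
Reagents that add atoms: none
Why: DMAP-catalysed acylation (nucleophilic catalysis) of the only free hydroxyl, the secondary C6 alcohol, by the aroyl chloride.

Step 17
Reactants: 27 4-O-triethylsilyl ether of the target ester
Product: 28 target CNP0153023.2
Conditions: HF·pyridine, THF, 0 °C → rt
Reagents that add atoms: none
Why: Fluoride-mediated cleavage of the tertiary triethylsilyl ether under mildly acidic conditions that should leave the benzoate ester and the trisubstituted alkene untouched.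

**Compound list**

1 | (S)-terpinen-4-ol | CC1=CC[C@](O)(C(C)C)CC1 | starting material
2 | (S)-terpinen-4-ol triethylsilyl ether | CC1=CC[C@](O[Si](CC)(CC)CC)(C(C)C)CC1 | intermediate
3 | ozonide of 2 (1,2,4-trioxolane across the former alkene, mixture at the two trioxolane carbons) | CC12CC[C@@](O[Si](CC)(CC)CC)(C(C)C)CC(OO1)O2 | intermediate (not isolated)
4 | (S)-3-isopropyl-6-oxo-3-(triethylsilyloxy)heptanal | CC(=O)CC[C@@](O[Si](CC)(CC)CC)(C(C)C)CC=O | intermediate
5 | (R)-5-isopropyl-2-methyl-5-(triethylsilyloxy)cyclopent-1-ene-1-carbaldehyde | CC1=C(C=O)[C@](O[Si](CC)(CC)CC)(C(C)C)CC1 | intermediate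
6 | (R)-triethyl[(1-isopropyl-3-methylcyclopent-2-en-1-yl)oxy]silane | CC1=C[C@](O[Si](CC)(CC)CC)(C(C)C)CC1 | intermediate
7 | (R)-1-isopropyl-3-methylcyclopent-2-en-1-ol | CC1=C[C@](O)(C(C)C)CC1 | intermediate
8 | cyclopentane-1,3-dione | O=C1CCC(=O)C1 | starting material
9 | (R)-(1-isopropyl-3-methylcyclopent-2-en-1-yloxy)diisopropylsilyl triflate | CC1=C[C@](O[Si](OS(=O)(=O)C(F)(F)F)(C(C)C)C(C)C)(C(C)C)CC1 | intermediate (not isolated)
10 | 3-{[diisopropyl((R)-1-isopropyl-3-methylcyclopent-2-en-1-yloxy)silyl]oxy}cyclopent-2-en-1-one (precursor of the key step) | CC1=C[C@](O[Si](C(C)C)(C(C)C)OC2=CC(=O)CC2)(C(C)C)CC1 | intermediate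
11 | cis-anti-cis photoadduct: cyclobutane C1–C5–C6–C10 cis-fused to the cyclopentane (H5 and C1-methyl cis, anti to O4) and to the cyclopentanone (O6 and H10 cis), O4 and O6 bridged by Si(iPr)2 | CC(C)[Si]1(C(C)C)O[C@@]2(C(C)C)CC[C@@]3(C)[C@@H]4C(=O)CC[C@]4(O1)[C@@H]23 | intermediate
12 | lithium enolate of 11 (C8=C9) | CC(C)[Si]1(C(C)C)O[C@@]2(C(C)C)CC[C@@]3(C)[C@@H]4C(O[Li])=CC[C@]4(O1)[C@@H]23 | intermediate (not isolated)
13 | C8-methylated photoadduct (methyl on the convex face, cis to H10) | CC(C)[Si]1(C(C)C)O[C@@]2(C(C)C)CC[C@@]3(C)[C@@H]4C(=O)[C@@H](C)C[C@]4(O1)[C@@H]23 | intermediate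
14 | cyclobutane-4,6-diol from desilylation of 13 | CC(C)[C@]1(O)CC[C@@]2(C)[C@@H]3C(=O)[C@@H](C)C[C@]3(O)[C@@H]12 | intermediate (not isolated)
15 | cis-fused 4-hydroxydaucane-6,9-dione (H5 cis to C1-methyl; C8 epimers, centre removed in step 11) | CC(C)[C@]1(O)CC[C@@]2(C)CC(=O)C(C)CC(=O)[C@@H]12 | intermediate
16 | 4-O-triethylsilyl ether of 15 | CC(C)[C@]1(O[Si](CC)(CC)CC)CC[C@@]2(C)CC(=O)C(C)CC(=O)[C@@H]12 | intermediate
17 | cis-fused 4-(triethylsilyloxy)dauc-7-ene-6,9-dione | CC(C)[C@]1(O[Si](CC)(CC)CC)CC[C@@]2(C)CC(=O)C(C)=CC(=O)[C@@H]12 | intermediate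
18 | potassium C9 enolate of 17 (C9=C10) | CC(C)[C@]1(O[Si](CC)(CC)CC)CC[C@@]2(C)C=C(O[K])C(C)=CC(=O)[C@@H]12 | intermediate (not isolated)
19 | cis-fused 6-oxo-4-(triethylsilyloxy)dauca-7,9-dien-9-yl triflate | CC(C)[C@]1(O[Si](CC)(CC)CC)CC[C@@]2(C)C=C(OS(=O)(=O)C(F)(F)F)C(C)=CC(=O)[C@@H]12 | intermediate
20 | cis-fused 4-(triethylsilyloxy)dauca-7,9-dien-6-one | CC(C)[C@]1(O[Si](CC)(CC)CC)CC[C@@]2(C)C=CC(C)=CC(=O)[C@@H]12 | intermediate
21 | lithium trienolate of 20 (C5=C6) | CC(C)[C@]1(O[Si](CC)(CC)CC)CC[C@@]2(C)C=CC(C)=CC(O[Li])=C12 | intermediate (not isolated)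
22 | trans-fused 4-(triethylsilyloxy)dauca-7,9-dien-6-one (H5 trans to C1-methyl, cis to O4) | CC(C)[C@]1(O[Si](CC)(CC)CC)CC[C@@]2(C)C=CC(C)=CC(=O)[C@H]12 | intermediate
23 | lithium dienolate from 1,6-reduction of 22 (C6=C7, C8=C9) | CC(C)[C@]1(O[Si](CC)(CC)CC)CC[C@@]2(C)CC=C(C)C=C(O[Li])[C@H]12 | intermediate (not isolated)
24 | trans-fused 4-(triethylsilyloxy)dauc-8-en-6-one (β,γ-enone) | CC(C)[C@]1(O[Si](CC)(CC)CC)CC[C@@]2(C)CC=C(C)CC(=O)[C@H]12 | intermediate (not isolated)
25 | trans-fused 4-(triethylsilyloxy)dauc-8-en-6-ol, O6 cis to H5 (H5/H6 trans) | CC(C)[C@]1(O[Si](CC)(CC)CC)CC[C@@]2(C)CC=C(C)C[C@@H](O)[C@H]12 | intermediate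
26 | 3,4-dimethoxybenzoyl chloride | COc1ccc(C(=O)Cl)cc1OC | starting material
27 | 4-O-triethylsilyl ether of the target 6-(3,4-dimethoxybenzoate) | CC(C)[C@]1(O[Si](CC)(CC)CC)CC[C@@]2(C)CC=C(C)C[C@@H](OC(=O)c3ccc(OC)c(OC)c3)[C@H]12 | intermediate
28 | CNP0153023.2, [(3R,3aR,4R,8aS)-3-hydroxy-6,8a-dimethyl-3-isopropyl-1,2,3,3a,4,5,8,8a-octahydroazulen-4-yl] 3,4-dimethoxybenzoate | COc1ccc(C(=O)O[C@@H]2CC(C)=CC[C@]3(C)CC[C@@](O)(C(C)C)[C@@H]23)cc1OC | target

**Summary**

Total step count: 17. Longest linear sequence: 17 steps (1 → 28); compounds 8 and 26 are purchased.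

Steps most likely to fail:

Step 14 (C5 inversion). The lithium enolate could form slowly at the hindered C5 methine, expel the C4 silyloxide by β-elimination, or be protonated with poor facial selectivity. Fallback, setting out from 20 and returning at 22: enolise without an anionic intermediate by treating 20 with Me3SiOTf and Et3N in CH2Cl2 at 0 °C to give the trimethylsilyl trienol ether F1. Then cleave the Si–O bond of F1 with Bu4NF in the presence of excess AcOH in THF at −78 °C, so that the enolate is protonated as it forms, on the convex face, to give 22.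

Step 15 (reduction cascade). The β,γ-enone could isomerise into conjugation and be over-reduced, or the ketone could be reduced to the wrong C6 epimer. Fallback, setting out from 22 and returning at 27: run the lithium–ammonia reduction with one equivalent of t-BuOH only and quench with NH4Cl to isolate β,γ-enone 24. Reduce 24 with LiBH(s-Bu)3 in THF at −78 °C, where hydride should add to the open face anti to the angular methyl and give the axial 6-epi alcohol F2. Mitsunobu esterification of F2 with 3,4-dimethoxybenzoic acid (PPh3, DIAD, toluene) then inverts C6 and gives ester 27 directly, bypassing 25.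

Step 6 (tether assembly). The hindered tertiary allylic alcohol may silylate incompletely or ionise in the presence of silyl triflate, and the silyl enol ether may hydrolyse. Fallback, setting out from 7 and returning at 10: silylate 7 with chlorodiisopropylsilane (imidazole, DMAP, CH2Cl2) to the alkoxy(diisopropyl)silane F3. Then join F3 to dione 8 by catalytic dehydrogenative Si–O coupling (Rh2(OAc)4, CH2Cl2, rt), which forms 10 with loss of hydrogen under neutral, salt-free conditions.

**Further compounds**

F1 | step 14 | trimethylsilyl trienol ether of 20 (C5=C6–OSiMe3, C7=C8, C9=C10) | CC(C)[C@]1(O[Si](CC)(CC)CC)CC[C@@]2(C)C=CC(C)=CC(O[Si](C)(C)C)=C12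
F2 | step 15 | trans-fused 4-(triethylsilyloxy)dauc-8-en-6-ol, 6-epimer of 25 (O6 trans to H5) | CC(C)[C@]1(O[Si](CC)(CC)CC)CC[C@@]2(C)CC=C(C)C[C@H](O)[C@H]12
F3 | step 6 | (R)-diisopropyl[(1-isopropyl-3-methylcyclopent-2-en-1-yl)oxy]silane | CC1=C[C@](O[SiH](C(C)C)C(C)C)(C(C)C)CC1
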